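Four neighbours meet at the spiro carbon: O1 and C3(=O) of the benzofuranone ring, C8 of the flavonol A ring and the hemiketal carbon, a 4-hydroxybenzoyl ketone in disguise. Two carbonyl-level carbons on one carbon are the mark of a 1,2-acyl shift, so the benzofuranone C2–C3 bond is disconnected to a 2-(flavonol-8-yl)-3-arylchromone 2,3-epoxide. In one operation a Lewis acid breaks the ketal-like C2–O bond, C4 moves from C3 to C2, the pyranone contracts to the benzofuranone, C3 becomes the aroyl ketone and the oxirane configuration passes to the quaternary carbon. The precursor is benzyl-protected, with a deactivated 3,5-dibromo-4-benzyloxyphenyl group on C3 and a flavonol 3-O-carbonate; one hydrogenolysis then frees O7–H for hemiketal closure.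

Key step: step 12

Locants: O1, C2, C3 and C4 refer to the upper chromone (later benzofuranone) unit. Primed locants refer to the lower flavone/flavonol unit. Ar is the aryl group on C3.

Remarks on the design
- **Configurations through the key step.** The (2R,3R)-oxirane, with inversion at C2, gives the (R)-quaternary carbon. In the target the same spatial arrangement is called S, because the hemiketal carbon outranks C3. The hemiketal carbon is R, with its OH syn to C3=O.
- **Deactivating Ar.** An O-acyl deactivator would not survive the basic chromone synthesis, and it would require one phenol to be told apart from six others. Two bromines ortho to a benzyl ether do the same job through their inductive pull and by twisting the benzyloxy group out of conjugation. They tolerate every step and leave in the final hydrogenolysis.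
- **The second chromone double bond.** A 3'-O-benzyl flavonol holds the more electron-rich and less crowded of the two chromone double bonds, so it would be oxidised first. The lower unit is therefore carried as the flavone. Its higher reactivity is used to bring in O3', which is then capped as an electron-withdrawing benzyl carbonate before C2=C3 is epoxidised.
- **Assumption.** The (R,R)-catalyst is written for the (2R,3R)-epoxide. Precedent does not fix the sense of induction for a tetrasubstituted chromone, so the (S,S)-catalyst is taken if a pilot run shows the opposite sense.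

Step 1
Reactants: 1 apigenin
Product: 2 tri-O-benzylapigenin [5,7-bis(benzyloxy)-2-(4-benzyloxyphenyl)chromen-4-one]
Conditions: BnBr (excess), K2CO3, DMF, 80 °C
Reagents that add atoms: benzyl bromide, BrCc1ccccc1
Why: Williamson ether synthesis; excess halide and heat also alkylate the hydrogen-bonded 5-OH, so all three phenols become hydrogenolysable ethers.

Step 2
Reactants: 2 tri-O-benzylapigenin
Product: 3 8-iodo-tri-O-benzylapigenin
Conditions: NIS, TFA (cat.), CH2Cl2–MeCN, 0 °C → rt
Reagents that add atoms: N-iodosuccinimide, O=C1CCC(=O)N1I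
Why: Electrophilic aromatic iodination goes to the phloroglucinol-type A ring, and in fully alkylated 5,7-dialkoxyflavones C8 is preferred over C6, which sits between two benzyloxy groups.

Step 3
Reactants: 3 8-iodo-tri-O-benzylapigenin
Product: 4 tri-O-benzylapigenin-8-carboxylic acid
Conditions: CO (1 atm), Pd(OAc)2, dppf, Et3N, DMF–H2O, 80 °C; aq HCl
Reagents that add atoms: carbon monoxide, [C-]#[O+]; water, O
Why: Palladium-catalysed hydroxycarbonylation of an aryl iodide (oxidative addition, CO insertion, hydrolysis of the acyl-palladium species) gives the hindered acid directly and avoids saponifying a 2,6-disubstituted benzoate.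

Step 4
Reactants: 5 4-hydroxyphenylacetic acid
Product: 6 3,5-dibromo-4-hydroxyphenylacetic acid
Conditions: Br2 (2.1 equiv), AcOH, rt
Reagents that add atoms: bromine, BrBr
Why: Electrophilic aromatic bromination of a para-substituted phenol fills the two ortho positions and then stops.

Step 5
Reactants: 6 3,5-dibromo-4-hydroxyphenylacetic acid; 7 phloroglucinol
Product: 8 2-(3,5-dibromo-4-hydroxyphenyl)-1-(2,4,6-trihydroxyphenyl)ethanone
Conditions: BF3·OEt2 (solvent), 85 °C; aq NaOAc
Reagents that add atoms: none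
Why: BF3-mediated Friedel–Crafts C-acylation of phloroglucinol by an arylacetic acid is the standard entry to 2,4,6-trihydroxydeoxybenzoins, and the symmetry of the phenol excludes regioisomers.

Step 6
Reactants: 8 2-(3,5-dibromo-4-hydroxyphenyl)-1-(2,4,6-trihydroxyphenyl)ethanone
Product: 9 1-[2,4-bis(benzyloxy)-6-hydroxyphenyl]-2-(4-benzyloxy-3,5-dibromophenyl)ethanone
Conditions: BnBr (3.1 equiv), K2CO3, acetone, reflux
Reagents that add atoms: benzyl bromide, BrCc1ccccc1
Why: Williamson etherification with three equivalents of halide spares the one ortho-hydroxyl that is hydrogen-bonded to the ketone, the usual selectivity of 2,4,6-trihydroxyaryl ketones.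

Step 7
Reactants: 4 tri-O-benzylapigenin-8-carboxylic acid; 9 1-[2,4-bis(benzyloxy)-6-hydroxyphenyl]-2-(4-benzyloxy-3,5-dibromophenyl)ethanone
Product: 11 3,5-bis(benzyloxy)-2-[(4-benzyloxy-3,5-dibromophenyl)acetyl]phenyl tri-O-benzylapigenin-8-carboxylate, via acid chloride 10 (not isolated)
Conditions: (COCl)2, DMF (cat.), CH2Cl2, 0 °C → rt; evaporate; 9, Et3N, DMAP (cat.), CH2Cl2, 0 °C → rt
Reagents that add atoms: oxalyl chloride, O=C(Cl)C(=O)Cl (chlorine of 10 only)
Why: Acid chloride formation followed by DMAP-catalysed O-acylation (nucleophilic catalysis) is the dependable way to esterify a 2,6-dioxygenated benzoic acid, and flavone-8-carbonyl chlorides are stable, known acylating agents.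

Step 8
Reactants: 11 aryl ester
Product: 13 5,7-bis(benzyloxy)-3-(4-benzyloxy-3,5-dibromophenyl)-2-(tri-O-benzylapigenin-8-yl)chromen-4-one, via 1,3-diketone 12 (not isolated)
Conditions: KOtBu, THF, 0 °C → rt; AcOH; then TsOH·H2O (cat.), toluene, 80 °C
Reagents that add atoms: none
Why: Baker–Venkataraman rearrangement (intramolecular Claisen-type acyl transfer from oxygen to the benzylic enolate carbon) and acid-catalysed cyclodehydration of the o-hydroxy-1,3-diketone form the classical route from 2-hydroxydeoxybenzoins to 2,3-diarylchromones.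

Step 9
Reactants: 13 chromone–flavone
Product: 15 5,7-bis(benzyloxy)-3-(4-benzyloxy-3,5-dibromophenyl)-2-(5,7,4'-tri-O-benzylkaempferol-8-yl)chromen-4-one (3'-OH free), via flavone epoxide 14 (not isolated)
Conditions: DMDO (acetone soln, ca. 3 equiv), CH2Cl2, 0 °C; evaporate; TsOH·H2O (cat.), CH2Cl2, rt
Reagents that add atoms: dimethyldioxirane, CC1(C)OO1
Why: Dioxirane epoxidation of a benzyl-protected flavone followed by acid-catalysed isomerisation of the oxirane to the 3-hydroxyflavone is an established flavonol synthesis; the flat, trisubstituted C2'=C3' bond should react well before the crowded tetrasubstituted C2=C3 bond, and the two transient stereocentres of 14 vanish on aromatisation.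

Step 10
Reactants: 15 chromone–flavonol
Product: 16 3'-O-benzyloxycarbonyl derivative of 15
Conditions: CbzCl, Et3N, DMAP (cat.), CH2Cl2, 0 °C
Reagents that add atoms: benzyl chloroformate, O=C(Cl)OCc1ccccc1
Why: O-acylation of the enolic 3'-OH with a chloroformate turns the electron-rich enol into an enol carbonate, which lowers the nucleophilicity of C2'=C3' and later falls off by hydrogenolysis.

Step 11
Reactants: 16 chromone–flavonol carbonate
Product: 17 (2R,3R)-2,3-epoxide of 16 (oxirane cis-fused to the pyranone; lower unit on C2 and Ar on C3 both anti to the oxirane oxygen)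
Conditions: (R,R)-N,N'-bis(3,5-di-tert-butylsalicylidene)-1,2-cyclohexanediaminomanganese(III) chloride (10 mol %), 4-phenylpyridine N-oxide (30 mol %), PhIO (3 equiv), CH2Cl2, 0 °C; filtration through Et3N-washed basic alumina, used at once
Reagents that add atoms: iodosylbenzene, O=Ic1ccccc1
Why: Jacobsen–Katsuki epoxidation, known for the C2=C3 bond of isoflavones and for tetrasubstituted chromenes, should deliver oxygen to the most nucleophilic alkene left (C2'=C3' is now an enol carbonate of an enone), and the chiral salen ligand chooses the alkene face, so both oxirane centres, necessarily cis on the ring, are set together.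

Step 12
Reactants: 17 (2R,3R)-epoxide
Product: 18 (R)-4,6-bis(benzyloxy)-2-(4-benzyloxy-3,5-dibromobenzoyl)-2-(3-O-benzyloxycarbonyl-5,7,4'-tri-O-benzylkaempferol-8-yl)benzofuran-3(2H)-one
Conditions: BF3·OEt2 (30 mol %), toluene–CH2Cl2 4:1, −78 °C; Et3N quench
Reagents that add atoms: none
Why: Proposed new method: BF3 binds the oxirane oxygen and the C2–O bond, the ketal-type bond next to ring O1, heterolyses while C4 slides from C3 to C2 and the C3–O bond collapses to the aryl ketone. The closest known reaction type is the Lewis-acid rearrangement of α,β-epoxy ketones to 1,3-dicarbonyl compounds by 1,2-acyl migration, including the contraction of 2,3-epoxycyclohexanones to 2-acylcyclopentanones, which has not been run on a fully substituted chromone epoxide. The benzofuran-3-one ring is closed by ring contraction, that is, by a 1,2-shift of an endocyclic bond inside the six-membered ring and not by an exo or endo cyclisation of a chain. The single stereocentre of 18 is dictated by the oxirane, because C4 bonds to the face of C2 opposite the leaving oxygen (inversion at C2), so the (2R,3R)-epoxide should give (R)-18; the orthogonal lower unit lends the cation little resonance help, and an apolar medium at −78 °C should keep the ion pair too short-lived for a ring flip that would expose the other face. The step needs acyl over aryl migration and C2–O over C3–O cleavage: the two meta bromines and the twisted benzyloxy group make Ar a poor bridging group, the migrating 2,4,6-trioxygenated aroyl carbon is electron-rich, and a cation at C3 next to the ketone cannot compete. Benzyl ethers and the enol carbonate should be inert to catalytic BF3 at this temperature.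

Step 13
Reactants: 18 (R)-diketone
Product: 20 target CNP0283000.1 (spiro carbon S; hemiketal carbon R; hemiketal OH syn to C3=O), via open keto-phenol 19 (not isolated)
Conditions: H2 (1 atm), 10% Pd/C, NaOAc (2.5 equiv), THF–H2O 9:1, rt
Reagents that add atoms: none
Why: Catalytic hydrogenolysis cleaves the six benzyl ethers and the benzyl carbonate (with loss of CO2) and hydrodehalogenates both aryl bromides, after which the freed O7'–H adds reversibly to the neighbouring aroyl ketone (5-exo-trig hemiketalisation), so the new centre settles under thermodynamic control as the epimer whose OH is hydrogen-bonded to C3=O while the quaternary carbon stays untouched.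

Compound list
1 | apigenin | O=c1cc(-c2ccc(O)cc2)oc2cc(O)cc(O)c12 | starting material
2 | tri-O-benzylapigenin | O=c1cc(-c2ccc(OCc3ccccc3)cc2)oc2cc(OCc3ccccc3)cc(OCc3ccccc3)c12 | intermediate
3 | 8-iodo-tri-O-benzylapigenin | O=c1cc(-c2ccc(OCc3ccccc3)cc2)oc2c(I)c(OCc3ccccc3)cc(OCc3ccccc3)c12 | intermediate
4 | tri-O-benzylapigenin-8-carboxylic acid | O=C(O)c1c(OCc2ccccc2)cc(OCc2ccccc2)c2c(=O)cc(-c3ccc(OCc4ccccc4)cc3)oc12 | intermediate
5 | 4-hydroxyphenylacetic acid | O=C(O)Cc1ccc(O)cc1 | starting material
6 | 3,5-dibromo-4-hydroxyphenylacetic acid | O=C(O)Cc1cc(Br)c(O)c(Br)c1 | intermediate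
7 | phloroglucinol | Oc1cc(O)cc(O)c1 | starting material
8 | 2-(3,5-dibromo-4-hydroxyphenyl)-1-(2,4,6-trihydroxyphenyl)ethanone | O=C(Cc1cc(Br)c(O)c(Br)c1)c1c(O)cc(O)cc1O | intermediate
9 | 1-[2,4-bis(benzyloxy)-6-hydroxyphenyl]-2-(4-benzyloxy-3,5-dibromophenyl)ethanone | O=C(Cc1cc(Br)c(OCc2ccccc2)c(Br)c1)c1c(O)cc(OCc2ccccc2)cc1OCc1ccccc1 | intermediate
10 | tri-O-benzylapigenin-8-carbonyl chloride | O=C(Cl)c1c(OCc2ccccc2)cc(OCc2ccccc2)c2c(=O)cc(-c3ccc(OCc4ccccc4)cc3)oc12 | intermediate
11 | aryl ester of 4 with the phenol of 9 | O=C(Oc1cc(OCc2ccccc2)cc(OCc2ccccc2)c1C(=O)Cc1cc(Br)c(OCc2ccccc2)c(Br)c1)c1c(OCc2ccccc2)cc(OCc2ccccc2)c2c(=O)cc(-c3ccc(OCc4ccccc4)cc3)oc12 | intermediate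
12 | 1-[2,4-bis(benzyloxy)-6-hydroxyphenyl]-2-(4-benzyloxy-3,5-dibromophenyl)-3-(tri-O-benzylapigenin-8-yl)propane-1,3-dione (epimerisable CH) | O=C(c1c(O)cc(OCc2ccccc2)cc1OCc1ccccc1)C(c1cc(Br)c(OCc2ccccc2)c(Br)c1)C(=O)c1c(OCc2ccccc2)cc(OCc2ccccc2)c2c(=O)cc(-c3ccc(OCc4ccccc4)cc3)oc12 | intermediate
13 | 5,7-bis(benzyloxy)-3-(4-benzyloxy-3,5-dibromophenyl)-2-(tri-O-benzylapigenin-8-yl)chromen-4-one | O=c1c(-c2cc(Br)c(OCc3ccccc3)c(Br)c2)c(-c2c(OCc3ccccc3)cc(OCc3ccccc3)c3c(=O)cc(-c4ccc(OCc5ccccc5)cc4)oc23)oc2cc(OCc3ccccc3)cc(OCc3ccccc3)c12 | intermediate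
14 | 2',3'-epoxide of 13 in the lower flavone unit (racemic oxirane) | O=c1c(-c2cc(Br)c(OCc3ccccc3)c(Br)c2)c(-c2c(OCc3ccccc3)cc(OCc3ccccc3)c3c2OC2(c4ccc(OCc5ccccc5)cc4)OC2C3=O)oc2cc(OCc3ccccc3)cc(OCc3ccccc3)c12 | intermediate
15 | 5,7-bis(benzyloxy)-3-(4-benzyloxy-3,5-dibromophenyl)-2-(5,7,4'-tri-O-benzylkaempferol-8-yl)chromen-4-one | O=c1c(-c2cc(Br)c(OCc3ccccc3)c(Br)c2)c(-c2c(OCc3ccccc3)cc(OCc3ccccc3)c3c(=O)c(O)c(-c4ccc(OCc5ccccc5)cc4)oc23)oc2cc(OCc3ccccc3)cc(OCc3ccccc3)c12 | intermediate
16 | 3'-O-benzyloxycarbonyl derivative of 15 | O=c1c(-c2cc(Br)c(OCc3ccccc3)c(Br)c2)c(-c2c(OCc3ccccc3)cc(OCc3ccccc3)c3c(=O)c(OC(=O)OCc4ccccc4)c(-c4ccc(OCc5ccccc5)cc4)oc23)oc2cc(OCc3ccccc3)cc(OCc3ccccc3)c12 | intermediate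
17 | (2R,3R)-2,3-epoxide of 16 | O=C1c2c(OCc3ccccc3)cc(OCc3ccccc3)cc2O[C@]2(c3c(OCc4ccccc4)cc(OCc4ccccc4)c4c(=O)c(OC(=O)OCc5ccccc5)c(-c5ccc(OCc6ccccc6)cc5)oc34)O[C@]12c1cc(Br)c(OCc2ccccc2)c(Br)c1 | intermediate
18 | (R)-4,6-bis(benzyloxy)-2-(4-benzyloxy-3,5-dibromobenzoyl)-2-(3-O-benzyloxycarbonyl-5,7,4'-tri-O-benzylkaempferol-8-yl)benzofuran-3(2H)-one | O=C1c2c(OCc3ccccc3)cc(OCc3ccccc3)cc2O[C@@]1(C(=O)c1cc(Br)c(OCc2ccccc2)c(Br)c1)c1c(OCc2ccccc2)cc(OCc2ccccc2)c2c(=O)c(OC(=O)OCc3ccccc3)c(-c3ccc(OCc4ccccc4)cc3)oc12 | intermediate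
19 | (R)-4,6-dihydroxy-2-(4-hydroxybenzoyl)-2-(kaempferol-8-yl)benzofuran-3(2H)-one | O=C1c2c(O)cc(O)cc2O[C@@]1(C(=O)c1ccc(O)cc1)c1c(O)cc(O)c2c(=O)c(O)c(-c3ccc(O)cc3)oc12 | intermediate
20 | CNP0283000.1 (spiro carbon S, hemiketal carbon R) | O=C1c2c(O)cc(O)cc2O[C@@]12c1c(cc(O)c3c(=O)c(O)c(-c4ccc(O)cc4)oc13)O[C@]2(O)c1ccc(O)cc1 | target

Total step count: 13. Longest linear sequence: 10 steps (steps 1–3 then 7–13, or steps 4–6 then 7–13).

Steps most likely to fail

1. **Step 12.** Ar may migrate instead of the acyl carbon. Alternatively, ionisation may give a free oxocarbenium ion that lives long enough for ring inversion, which would erode the transfer of configuration.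
 - The fallback sets out from 3 and comes back at 20. It makes the quaternary carbon by Pinhey arylation of a β-dicarbonyl compound, a reaction type established for 2-acylated benzofuran-3(2H)-ones and for 2,4,6-trialkoxyaryl groups.
 - Palladium-catalysed stannylation of 3 (hexabutylditin, Pd(PPh3)4, toluene, reflux) gives 8-(tributylstannyl)-tri-O-benzylapigenin F1. Tin–lead exchange (Pb(OAc)4, cat. Hg(OAc)2, CHCl3) gives (tri-O-benzylapigenin-8-yl)lead triacetate F2.
 - Separately, commercial methyl 2,4,6-trihydroxybenzoate is dibenzylated (BnBr, K2CO3) to methyl 2,4-bis(benzyloxy)-6-hydroxybenzoate F3. O-alkylation with commercial 2-bromo-4'-benzyloxyacetophenone gives the phenacyl ether F4. Dieckmann-type condensation (KOtBu) closes it to 2-(4-benzyloxybenzoyl)-4,6-bis(benzyloxy)benzofuran-3(2H)-one F5.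
 - F2 and F5 (pyridine, CHCl3, 40 °C) should give the racemic 2-aroyl-2-(tri-O-benzylapigenin-8-yl)benzofuranone F6. No other alkene is left, so DMDO and then catalytic TsOH convert its flavone unit into the racemic flavonol F7.
 - Preparative HPLC on a chiral stationary phase delivers the (R)-flavonol F8. Hydrogenolysis (H2, Pd/C) leads through 19 to 20.

2. **Step 11.** Oxygen transfer to a crowded, electron-poor tetrasubstituted alkene may be slow. Facial selectivity may be poor, the enol carbonate double bond may be oxidised in competition, and the oxirane may open on the Lewis-acidic catalyst.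
 - The fallback sets out from 16 and comes back at 18. It secures the absolute configuration by resolution instead of catalysis.
 - An excess of DMDO (CH2Cl2–acetone, 0 °C, no metal) should give the racemic cis-epoxide, that is 17 together with the (2S,3S)-epoxide F9.
 - The mixture is rearranged as in step 12 to 18 and the (S)-diketone F10. Both are configurationally stable and are separated by preparative HPLC or SFC on a polysaccharide chiral phase.

3. **Step 8.** Acyl transfer onto the doubly ortho-substituted ester carbonyl may be sluggish, and cleavage of the aryl ester by the base may compete.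
 - The fallback sets out from 3 and 9 and comes back at 13. It replaces the ester electrophile with the far less hindered aldehyde.
 - Palladium-catalysed formylation of 3 (CO/H2, Pd(OAc)2, di-1-adamantyl-n-butylphosphine, Et3N, toluene, 100 °C) gives tri-O-benzylapigenin-8-carbaldehyde F11.
 - Piperidine-catalysed Knoevenagel condensation with 9 and oxa-Michael closure (EtOH, reflux) gives the 2,3-diarylchroman-4-one F12.
 - Dehydrogenation with DDQ (dioxane, reflux) gives 13.

Further compounds
F1 | step 12 | 8-(tributylstannyl)-tri-O-benzylapigenin | CCCC[Sn](CCCC)(CCCC)c1c(OCc2ccccc2)cc(OCc2ccccc2)c2c(=O)cc(-c3ccc(OCc4ccccc4)cc3)oc12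
F2 | step 12 | (tri-O-benzylapigenin-8-yl)lead triacetate | CC(=O)O[Pb](OC(C)=O)(OC(C)=O)c1c(OCc2ccccc2)cc(OCc2ccccc2)c2c(=O)cc(-c3ccc(OCc4ccccc4)cc3)oc12
F3 | step 12 | methyl 2,4-bis(benzyloxy)-6-hydroxybenzoate | COC(=O)c1c(O)cc(OCc2ccccc2)cc1OCc1ccccc1
F4 | step 12 | methyl 2,4-bis(benzyloxy)-6-[2-(4-benzyloxyphenyl)-2-oxoethoxy]benzoate | COC(=O)c1c(OCC(=O)c2ccc(OCc3ccccc3)cc2)cc(OCc2ccccc2)cc1OCc1ccccc1
F5 | step 12 | 2-(4-benzyloxybenzoyl)-4,6-bis(benzyloxy)benzofuran-3(2H)-one | O=C(c1ccc(OCc2ccccc2)cc1)C1Oc2cc(OCc3ccccc3)cc(OCc3ccccc3)c2C1=O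
F6 | step 12 | rac-2-(4-benzyloxybenzoyl)-4,6-bis(benzyloxy)-2-(tri-O-benzylapigenin-8-yl)benzofuran-3(2H)-one | O=C1c2c(OCc3ccccc3)cc(OCc3ccccc3)cc2OC1(C(=O)c1ccc(OCc2ccccc2)cc1)c1c(OCc2ccccc2)cc(OCc2ccccc2)c2c(=O)cc(-c3ccc(OCc4ccccc4)cc3)oc12
F7 | step 12 | rac-2-(4-benzyloxybenzoyl)-4,6-bis(benzyloxy)-2-(5,7,4'-tri-O-benzylkaempferol-8-yl)benzofuran-3(2H)-one | O=C1c2c(OCc3ccccc3)cc(OCc3ccccc3)cc2OC1(C(=O)c1ccc(OCc2ccccc2)cc1)c1c(OCc2ccccc2)cc(OCc2ccccc2)c2c(=O)c(O)c(-c3ccc(OCc4ccccc4)cc3)oc12
F8 | step 12 | (R)-enantiomer of F7 | O=C1c2c(OCc3ccccc3)cc(OCc3ccccc3)cc2O[C@@]1(C(=O)c1ccc(OCc2ccccc2)cc1)c1c(OCc2ccccc2)cc(OCc2ccccc2)c2c(=O)c(O)c(-c3ccc(OCc4ccccc4)cc3)oc12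
F9 | step 11 | (2S,3S)-epoxide, enantiomer of 17 | O=C1c2c(OCc3ccccc3)cc(OCc3ccccc3)cc2O[C@@]2(c3c(OCc4ccccc4)cc(OCc4ccccc4)c4c(=O)c(OC(=O)OCc5ccccc5)c(-c5ccc(OCc6ccccc6)cc5)oc34)O[C@@]12c1cc(Br)c(OCc2ccccc2)c(Br)c1
F10 | step 11 | (S)-diketone, enantiomer of 18 | O=C1c2c(OCc3ccccc3)cc(OCc3ccccc3)cc2O[C@]1(C(=O)c1cc(Br)c(OCc2ccccc2)c(Br)c1)c1c(OCc2ccccc2)cc(OCc2ccccc2)c2c(=O)c(OC(=O)OCc3ccccc3)c(-c3ccc(OCc4ccccc4)cc3)oc12
F11 | step 8 | tri-O-benzylapigenin-8-carbaldehyde | O=Cc1c(OCc2ccccc2)cc(OCc2ccccc2)c2c(=O)cc(-c3ccc(OCc4ccccc4)cc3)oc12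
F12 | step 8 | 5,7-bis(benzyloxy)-3-(4-benzyloxy-3,5-dibromophenyl)-2-(tri-O-benzylapigenin-8-yl)chroman-4-one (racemic, mixture of diastereomers) | O=C1c2c(OCc3ccccc3)cc(OCc3ccccc3)cc2OC(c2c(OCc3ccccc3)cc(OCc3ccccc3)c3c(=O)cc(-c4ccc(OCc5ccccc5)cc4)oc23)C1c1cc(Br)c(OCc2ccccc2)c(Br)c1
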